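The bonds cut are C4a–C4 and C4–C3. Within ring C, the carbonyl carbon C4 has no carbon neighbours other than C4a (ring A) and C3, which bears the methoxy group and sits α to the future C2 ketone on the ring B side. C4 can therefore come from carbon monoxide. One palladium-catalysed carbonylative α-arylation joins an aryl iodide, carbon monoxide and a ketone enolate and should deliver the complete open-chain 1,3-diketone without closing a ring. The iodoarene carries iodine at C4a between a MOM-protected C8a oxygen and a benzyl-protected C5 oxygen; the ketone is 2,3-bis(benzyloxy)phenyl methoxymethyl ketone.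

Key step: step 7

Remark: diketones 14 and 15 are drawn as diketo forms although enol (and for 15 cyclic hemiketal) tautomers will be present; the C3 centre formed in step 7 is racemic and vanishes in step 8.

Step 1
Reactants: 1 3-hydroxy-4,5-dimethoxybenzaldehyde
Product: 2 3-hydroxy-2-iodo-4,5-dimethoxybenzaldehyde
Conditions: ICl, pyridine/1,4-dioxane, 0 °C to rt
Reagents that add atoms: iodine monochloride, ClI
Why: Electrophilic aromatic iodination should go to C2 of the benzaldehyde, the only free position ortho to the hydroxyl and also para to the C5 methoxy group (the pattern seen in the 2-halogenation of isovanillin), while C6 is shielded by the in-plane methyl of the C5 methoxy group.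

Step 2
Reactants: 2 3-hydroxy-2-iodo-4,5-dimethoxybenzaldehyde
Product: 3 2-iodo-4,5-dimethoxy-3-(methoxymethoxy)benzaldehyde
Conditions: MOMCl, iPr2NEt, CH2Cl2, 0 °C to rt
Reagents that add atoms: chloromethyl methyl ether, COCCl
Why: O-Alkylation of the phenol with the highly reactive α-chloro ether (Williamson-type acetal formation) should succeed even though the hydroxyl is flanked by iodine and a methoxy group.

Step 3
Reactants: 3 2-iodo-4,5-dimethoxy-3-(methoxymethoxy)benzaldehyde
Product: 5 2-iodo-4,5-dimethoxy-3-(methoxymethoxy)phenol, via aryl formate 4 (not isolated)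
Conditions: mCPBA, CH2Cl2, 0 °C to rt; then K2CO3 (cat.), MeOH, rt; aq. Na2S2O3 wash
Reagents that add atoms: 3-chloroperoxybenzoic acid, OOC(=O)c1cccc(Cl)c1
Why: Baeyer–Villiger (Dakin-type) oxidation of the electron-rich aldehyde proceeds by aryl migration to formate 4, which catalytic carbonate in methanol cleaves to the phenol; the MOM ether tolerates the weak carboxylic acid, and the thiosulfate wash returns any iodine oxidised by the peracid to the aryl iodide.

Step 4
Reactants: 5 2-iodo-4,5-dimethoxy-3-(methoxymethoxy)phenol
Product: 6 1-(benzyloxy)-2-iodo-4,5-dimethoxy-3-(methoxymethoxy)benzene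
Conditions: BnBr, K2CO3, DMF, rt
Reagents that add atoms: benzyl bromide, BrCc1ccccc1
Why: Williamson ether synthesis on the phenoxide with a primary benzylic bromide leaves the MOM acetal and the aryl iodide untouched under these basic conditions.

Step 5
Reactants: 7 3-bromobenzene-1,2-diol
Product: 8 1,2-bis(benzyloxy)-3-bromobenzene
Conditions: BnBr (2.2 equiv), K2CO3, DMF, 60 °C, under N2
Reagents that add atoms: benzyl bromide, BrCc1ccccc1
Why: Twofold Williamson etherification of the catechol should be clean when air is excluded to prevent quinone formation.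

Step 6
Reactants: 8 1,2-bis(benzyloxy)-3-bromobenzene; 9 N,2-dimethoxy-N-methylacetamide
Product: 12 1-[2,3-bis(benzyloxy)phenyl]-2-methoxyethan-1-one, via aryllithium 10 (not isolated), via lithium hemiaminal alkoxide 11 (not isolated)
Conditions: n-BuLi, THF, −78 °C; then 9, −78 to 0 °C; then 1 M HCl
Reagents that add atoms: none
Why: Bromine–lithium exchange at −78 °C is faster than any attack on the benzyl ethers, and the aryllithium adds only once to the amide (Weinreb ketone synthesis) because the chelated tetrahedral adduct 11 survives until the acidic quench.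

Step 7
Reactants: 6 1-(benzyloxy)-2-iodo-4,5-dimethoxy-3-(methoxymethoxy)benzene; 12 1-[2,3-bis(benzyloxy)phenyl]-2-methoxyethan-1-one; 13 carbon monoxide
Product: 14 1-[6-(benzyloxy)-3,4-dimethoxy-2-(methoxymethoxy)phenyl]-3-[2,3-bis(benzyloxy)phenyl]-2-methoxypropane-1,3-dione (racemic)
Conditions: Pd(dba)2 (5 mol %), Xantphos (5 mol %), CO (5 bar), K3PO4 (3 equiv), 1,4-dioxane, 90 °C
Reagents that add atoms: none
Why: Zerovalent palladium inserts into the C4a–I bond of 6, carbon monoxide migrates in to give an aroyl–palladium complex, the potassium enolate of 12 (formed by K3PO4 at its only enolisable carbon) replaces iodide on palladium, and reductive elimination forms C4–C3 after C4a–C4. This is the known palladium-catalysed carbonylative α-arylation of ketones with aryl iodides to 1,3-diketones. No ring is closed, and the C3 stereocentre arises racemic and uncontrolled, which is harmless because it is enolisable and becomes sp2 in step 8. Carbonylation must outrun direct α-arylation: the two ortho oxygen substituents crowd the aryl–palladium bond and so favour insertion of carbon monoxide, helped by 5 bar of CO and the large bite angle of Xantphos. C-Acylation must beat O-acylation: the carbon-bound palladium enolate and the removal of 14 from the equilibrium as its stabilised enolate favour the diketone.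

Step 8
Reactants: 14 1-[6-(benzyloxy)-3,4-dimethoxy-2-(methoxymethoxy)phenyl]-3-[2,3-bis(benzyloxy)phenyl]-2-methoxypropane-1,3-dione
Product: 16 5-(benzyloxy)-2-[2,3-bis(benzyloxy)phenyl]-3,7,8-trimethoxy-4H-chromen-4-one, via hydroxy diketone 15 (not isolated)
Conditions: HCl (1.25 M in MeOH), THF, 55 °C
Reagents that add atoms: none
Why: Acid-catalysed acetal cleavage frees the C8a phenol, the only free hydroxyl, which adds to the ring B carbonyl and loses water (cyclodehydration of an o-hydroxyaryl 1,3-diketone, as in the last stage of a Baker–Venkataraman flavone synthesis), so ring C can close only through the C8a oxygen while the benzyl ethers stay on.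

Step 9
Reactants: 16 5-(benzyloxy)-2-[2,3-bis(benzyloxy)phenyl]-3,7,8-trimethoxy-4H-chromen-4-one
Product: 17 5,2',3'-trihydroxy-3,7,8-trimethoxyflavone
Conditions: H2 (1 atm), 10% Pd/C, EtOAc/MeOH, rt
Reagents that add atoms: none
Why: Catalytic hydrogenolysis cleaves the three benzylic C–O bonds, while the tetrasubstituted vinylogous-ester C2–C3 double bond of the flavone and the aryl methyl ethers should not be reduced at ambient pressure.

Compound list
1 | 3-hydroxy-4,5-dimethoxybenzaldehyde | COc1cc(C=O)cc(O)c1OC | starting material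
2 | 3-hydroxy-2-iodo-4,5-dimethoxybenzaldehyde | COc1cc(C=O)c(I)c(O)c1OC | intermediate
3 | 2-iodo-4,5-dimethoxy-3-(methoxymethoxy)benzaldehyde | COCOc1c(I)c(C=O)cc(OC)c1OC | intermediate
4 | 2-iodo-4,5-dimethoxy-3-(methoxymethoxy)phenyl formate | COCOc1c(I)c(OC=O)cc(OC)c1OC | intermediate
5 | 2-iodo-4,5-dimethoxy-3-(methoxymethoxy)phenol | COCOc1c(I)c(O)cc(OC)c1OC | intermediate
6 | 1-(benzyloxy)-2-iodo-4,5-dimethoxy-3-(methoxymethoxy)benzene | COCOc1c(OC)c(OC)cc(OCc2ccccc2)c1I | intermediate
7 | 3-bromobenzene-1,2-diol | Oc1cccc(Br)c1O | starting material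
8 | 1,2-bis(benzyloxy)-3-bromobenzene | Brc1cccc(OCc2ccccc2)c1OCc1ccccc1 | intermediate
9 | N,2-dimethoxy-N-methylacetamide | COCC(=O)N(C)OC | starting material
10 | [2,3-bis(benzyloxy)phenyl]lithium | [Li]c1cccc(OCc2ccccc2)c1OCc1ccccc1 | intermediate
11 | lithium 1-[2,3-bis(benzyloxy)phenyl]-2-methoxy-1-[methoxy(methyl)amino]ethan-1-olate (racemic) | [Li]OC(COC)(N(C)OC)c1cccc(OCc2ccccc2)c1OCc1ccccc1 | intermediate
12 | 1-[2,3-bis(benzyloxy)phenyl]-2-methoxyethan-1-one | COCC(=O)c1cccc(OCc2ccccc2)c1OCc1ccccc1 | intermediate
13 | carbon monoxide | [C-]#[O+] | starting material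
14 | 1-[6-(benzyloxy)-3,4-dimethoxy-2-(methoxymethoxy)phenyl]-3-[2,3-bis(benzyloxy)phenyl]-2-methoxypropane-1,3-dione (racemic) | COCOc1c(OC)c(OC)cc(OCc2ccccc2)c1C(=O)C(OC)C(=O)c1cccc(OCc2ccccc2)c1OCc1ccccc1 | intermediate
15 | 1-[6-(benzyloxy)-2-hydroxy-3,4-dimethoxyphenyl]-3-[2,3-bis(benzyloxy)phenyl]-2-methoxypropane-1,3-dione (racemic) | COc1cc(OCc2ccccc2)c(C(=O)C(OC)C(=O)c2cccc(OCc3ccccc3)c2OCc2ccccc2)c(O)c1OC | intermediate
16 | 5-(benzyloxy)-2-[2,3-bis(benzyloxy)phenyl]-3,7,8-trimethoxy-4H-chromen-4-one | COc1cc(OCc2ccccc2)c2c(=O)c(OC)c(-c3cccc(OCc4ccccc4)c3OCc3ccccc3)oc2c1OC | intermediate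
17 | 5,2',3'-trihydroxy-3,7,8-trimethoxyflavone | COc1cc(O)c2c(=O)c(OC)c(-c3cccc(O)c3O)oc2c1OC | target

Total step count: 9. Longest linear sequence: 7 steps (steps 1, 2, 3, 4, 7, 8, 9).

Steps most likely to fail

Step 7. Palladium may join the enolate directly to the aryl group before carbon monoxide is taken up, the crowded aroyl–palladium may acylate the enolate at oxygen, or the catalyst may stall at the di-ortho-substituted aryl iodide. The fallback sets out from 6 and returns at 14, forming the same two bonds in separate operations with carbon dioxide as the source of C4. Iodine–magnesium exchange on 6 (iPrMgCl·LiCl, THF, −20 °C) should give [6-(benzyloxy)-3,4-dimethoxy-2-(methoxymethoxy)phenyl]magnesium chloride F1, which is carboxylated with CO2 and worked up with mild acid to 6-(benzyloxy)-3,4-dimethoxy-2-(methoxymethoxy)benzoic acid F2. Carbonyldiimidazole in THF converts F2 under neutral conditions into [6-(benzyloxy)-3,4-dimethoxy-2-(methoxymethoxy)phenyl](1H-imidazol-1-yl)methanone F3. A crossed Claisen condensation of F3 with the lithium enolate of 12 (LiN(SiMe3)2, 2 equiv, THF, −78 °C to rt) should then deliver 14.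

Step 1. Iodination may stray to C6, para to the hydroxyl, or occur twice. The fallback sets out from 1 and returns at 6, placing iodine last by directed metalation. MOM protection of 1 (MOMCl, iPr2NEt) gives 4,5-dimethoxy-3-(methoxymethoxy)benzaldehyde F4. Baeyer–Villiger oxidation with mCPBA gives 3,4-dimethoxy-5-(methoxymethoxy)phenyl formate F5, which is methanolysed in the same flask (K2CO3, MeOH) to 3,4-dimethoxy-5-(methoxymethoxy)phenol F6. Benzylation (BnBr, K2CO3, DMF) gives 1-(benzyloxy)-3,4-dimethoxy-5-(methoxymethoxy)benzene F7. Directed ortho-lithiation with n-BuLi in THF at 0 °C is steered by the MOM group, whose only free ortho position is the carbon between the two oxygens, and should give [2-(benzyloxy)-4,5-dimethoxy-6-(methoxymethoxy)phenyl]lithium F8. Quenching F8 with I2 gives 6. This sequence also keeps iodine out of the peracid step.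

Step 9. Hydrogen may add across C2–C3 of ring C, cleavage of the crowded C5 benzyl ether may stall on a catalyst poisoned by traces of iodide or phosphine, or the catechol may oxidise in air during a slow reaction. The fallback sets out from 16 and returns at 17 with no new compound (F0). Lewis-acid debenzylation with BCl3 and pentamethylbenzene as cation scavenger in CH2Cl2 at −78 °C cleaves aryl benzyl ethers without hydrogen and should leave the methyl ethers in place at that temperature.

Further compounds
F1 | step 7 | [6-(benzyloxy)-3,4-dimethoxy-2-(methoxymethoxy)phenyl]magnesium chloride | COCOc1c(OC)c(OC)cc(OCc2ccccc2)c1[Mg]Cl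
F2 | step 7 | 6-(benzyloxy)-3,4-dimethoxy-2-(methoxymethoxy)benzoic acid | COCOc1c(OC)c(OC)cc(OCc2ccccc2)c1C(=O)O
F3 | step 7 | [6-(benzyloxy)-3,4-dimethoxy-2-(methoxymethoxy)phenyl](1H-imidazol-1-yl)methanone | COCOc1c(OC)c(OC)cc(OCc2ccccc2)c1C(=O)n1ccnc1
F4 | step 1 | 4,5-dimethoxy-3-(methoxymethoxy)benzaldehyde | COCOc1cc(C=O)cc(OC)c1OC
F5 | step 1 | 3,4-dimethoxy-5-(methoxymethoxy)phenyl formate | COCOc1cc(OC=O)cc(OC)c1OC
F6 | step 1 | 3,4-dimethoxy-5-(methoxymethoxy)phenol | COCOc1cc(O)cc(OC)c1OC
F7 | step 1 | 1-(benzyloxy)-3,4-dimethoxy-5-(methoxymethoxy)benzene | COCOc1cc(OCc2ccccc2)cc(OC)c1OC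
F8 | step 1 | [2-(benzyloxy)-4,5-dimethoxy-6-(methoxymethoxy)phenyl]lithium | [Li]c1c(OCOC)c(OC)c(OC)cc1OCc1ccccc1
F0 | step 9 | none | none
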